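**Plan**

1. Retrosynthesis: cut the C8–O ester bond, the C3–C4 epoxide (back to an alkene), the C4–C15 bond (methyl from the enol triflate of a C4 ketone), the C5–H bond and the C10–O/C9–H bonds (both back to alkenes), and finally C1–C10 and C7–C8, which divides the seven-membered ring between an alkenylcyclopentene and a vinyldiazoacetate.
2. Forward: the five-membered ring is bought as cyclopent-2-enone and receives its side chain by cross-coupling; the seven-membered ring (C1, C5, C6, C7, C8, C9, C10) closes in step 7; the epoxide ring is made in step 18 and the ester is attached last.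
3. Enabling feature: in the seven-membered ring H1, H7 and H8 lie on one face and C9–C10 sits between C1 and C8, so the ring is a masked 1,4-cycloheptadiene (C5=C6, C9=C10). Its sp3 carbons C1, C7 and C8 are the ones a boat Cope rearrangement of a cis-dialkenylcyclopropane C1–C5–C10 delivers in this relative configuration.
4. Stereochemistry: C1 from the chiral dirhodium catalyst; C7 and C8 from the boat Cope transition state; C9/C10 from C8-hydroxyl-directed epoxidation and hydride opening; C5 from hydroxyl-directed hydrogenation; C3/C4 from epoxidation on the face away from the silylated C10 oxygen.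

Key step: step 7

Numbering: guaiane numbering throughout (five-membered ring C1–C5 with C1 and C5 at the ring fusion; seven-membered ring C1, C10, C9, C8, C7, C6, C5; C14 on C10, C15 on C4); β is the face of the C8 oxygen, α the other; H1, H7 and H8 are α.

Assumption: the catalyst of step 7 is taken to be the enantiomer whose attack on the ring alkene delivers the drawn configuration at C1.

**Route**

Step 1
Reactants: 1 cyclopent-2-en-1-one
Product: 2 2-iodocyclopent-2-en-1-one
Conditions: I2, pyridine, CH2Cl2, 0 °C to rt
Reagents that add atoms: iodine, II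
Why: α-Iodination of the enone by conjugate addition of pyridine, iodination of the enolate and elimination (Baylis–Hillman-type addition–elimination) is the standard route to 2-iodoenones and creates no stereocentre.

Step 2
Reactants: 2 2-iodocyclopent-2-en-1-one
Product: 3 6-iodo-1,4-dioxaspiro[4.4]non-6-ene
Conditions: HOCH2CH2OH, TsOH·H2O (cat.), benzene, reflux, azeotropic removal of water
Reagents that add atoms: ethylene glycol, OCCO
Why: Acid-catalysed ketalisation of a 2-haloenone is well established and gives the dioxolane with the double bond in its original position.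

Step 3
Reactants: 3 6-iodo-1,4-dioxaspiro[4.4]non-6-ene; 4 (E)-3-methylbut-1-enylboronic acid pinacol ester
Product: 5 6-[(E)-3-methylbut-1-enyl]-1,4-dioxaspiro[4.4]non-6-ene
Conditions: Pd(dppf)Cl2 (5 mol %), K3PO4, THF/H2O, 60 °C
Reagents that add atoms: none
Why: Suzuki–Miyaura coupling of the alkenyl iodide with the (E)-alkenylboronate proceeds with retention of both alkene geometries and gives the 1,3-diene.

Step 4
Reactants: 6 glycine methyl ester hydrochloride
Product: 7 methyl diazoacetate
Conditions: NaNO2, H2SO4 (cat.), H2O/CH2Cl2, −5 °C; used as a CH2Cl2 solution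
Reagents that add atoms: sodium nitrite, [Na+].[O-]N=O
Why: Diazotisation of the primary amine of an α-amino ester gives a diazonium ion that loses its acidic α-proton to form the stabilised diazo ester.

Step 5
Reactants: 7 methyl diazoacetate; 8 (tert-butyldimethylsilyloxy)acetaldehyde
Product: 9 methyl 4-(tert-butyldimethylsilyloxy)-2-diazo-3-hydroxybutanoate (racemic)
Conditions: DBU (20 mol %), MeCN, rt
Reagents that add atoms: none
Why: Base-catalysed aldol-type addition of the nucleophilic diazo carbon to the aldehyde gives the β-hydroxy α-diazo ester, whose racemic carbinol centre is removed in step 6.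

Step 6
Reactants: 9 methyl 4-(tert-butyldimethylsilyloxy)-2-diazo-3-hydroxybutanoate
Product: 10 methyl (E)-4-(tert-butyldimethylsilyloxy)-2-diazobut-3-enoate
Conditions: POCl3, Et3N, CH2Cl2, 0 °C; used at once
Reagents that add atoms: none
Why: Dehydration of the β-hydroxy α-diazo ester through its dichlorophosphate (E2-type elimination) gives the conjugated vinyldiazoacetate, and the E enol ether should be favoured because the silyloxy and diazoester groups lie anti in the elimination.

Step 7
Reactants: 5 6-[(E)-3-methylbut-1-enyl]-1,4-dioxaspiro[4.4]non-6-ene; 10 methyl (E)-4-(tert-butyldimethylsilyloxy)-2-diazobut-3-enoate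
Product: 13 methyl 8β-(tert-butyldimethylsilyloxy)-4,4-(ethylenedioxy)-1αH,7αH-15-norguaia-5,9-dien-14-oate, via trans-dialkenylcyclopropane 11 (not isolated), via cis-dialkenylcyclopropane 12 (not isolated)
Conditions: Rh2(DOSP)4 (dirhodium tetrakis[N-(4-dodecylbenzenesulfonyl)prolinate], 1 mol %, using the enantiomer that gives (1R)-13), hexanes, −40 °C to rt, slow addition of 10 (1.5 equiv); then toluene, 110 °C
Reagents that add atoms: none
Why: The rhodium carbenoid formed from 10 with loss of N2 is attacked by C1, the unsubstituted end of the ring alkene of 5, and closes onto C5; as is usual for donor/acceptor carbenoids and cyclic alkenes the silyloxyvinyl group should come to lie over the five-membered ring, so the first product 11 has its two alkenyl groups trans, and heating lets the weak, doubly allylic C5–C10 bond open and re-close until C10 has inverted to 12 (C1 and C5 cannot invert, since the bicycle must stay cis-fused). The closest known reactions are the dirhodium-catalysed tandem cyclopropanation/Cope rearrangement of vinyldiazoacetates with 1,3-dienes and the thermal rearrangement of trans-1,2-divinylcyclopropanes to 1,4-cycloheptadienes through their cis isomers. The seven-membered ring closes by [3,3]-sigmatropic ring expansion of 12 through a boat transition state, in which C7–C8 forms while C5–C10 breaks and C1–C10 is kept. C1 is set in the cyclopropanation by the chiral catalyst, which chooses between the enantiotopic faces of the ring alkene, and C7 and C8 are set relative to C1 by the boat geometry, where the E substituents (isopropyl and silyloxy) point outward and H7 and H8 point toward H1. The step needs site selectivity, which the substrate supplies because donor/acceptor carbenoids do not cyclopropanate the trans-disubstituted side-chain alkene and attack at C1 places the developing charge on C5 next to that alkene; it also needs reaction at the carbenoid carbon and not at the silyloxy-bearing vinylogous carbon, which the hydrocarbon solvent and the bulky prolinate ligands favour.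

Step 8
Reactants: 13 methyl 8β-(tert-butyldimethylsilyloxy)-4,4-(ethylenedioxy)-1αH,7αH-15-norguaia-5,9-dien-14-oate
Product: 14 8β-(tert-butyldimethylsilyloxy)-4,4-(ethylenedioxy)-1αH,7αH-15-norguaia-5,9-dien-14-ol
Conditions: i-Bu2AlH (2.5 equiv), CH2Cl2, −78 °C
Reagents that add atoms: none
Why: Hydride reduction of the α,β-unsaturated ester with i-Bu2AlH proceeds in 1,2-fashion to the allylic alcohol at low temperature and leaves ketal, silyl ether and both alkenes alone.

Step 9
Reactants: 14 8β-(tert-butyldimethylsilyloxy)-4,4-(ethylenedioxy)-1αH,7αH-15-norguaia-5,9-dien-14-ol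
Product: 16 8β-(tert-butyldimethylsilyloxy)-4,4-(ethylenedioxy)-1αH,7αH-15-norguaia-5,9-diene, via allylic mesylate 15 (not isolated)
Conditions: MsCl, Et3N, THF, −20 °C; then LiEt3BH, −20 to 0 °C
Reagents that add atoms: none
Why: SN2 displacement of the primary allylic mesylate by the strongly nucleophilic hydride LiEt3BH gives the C14 methyl group without allylic transposition, since the alternative SN2′ site C9 is secondary and flanked by the silyloxy-bearing carbon.

Step 10
Reactants: 16 8β-(tert-butyldimethylsilyloxy)-4,4-(ethylenedioxy)-1αH,7αH-15-norguaia-5,9-diene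
Product: 17 4,4-(ethylenedioxy)-1αH,7αH-15-norguaia-5,9-dien-8β-ol
Conditions: Bu4NF, THF, 0 °C to rt
Reagents that add atoms: none
Why: Fluoride-mediated desilylation frees the C8 hydroxyl that directs the next three steps.

Step 11
Reactants: 17 4,4-(ethylenedioxy)-1αH,7αH-15-norguaia-5,9-dien-8β-ol
Product: 18 9β,10β-epoxy-4,4-(ethylenedioxy)-1αH,7αH-15-norguai-5-en-8β-ol
Conditions: VO(acac)2 (5 mol %), t-BuOOH (1.2 equiv), CH2Cl2, 0 °C to rt
Reagents that add atoms: tert-butyl hydroperoxide, CC(C)(C)OO
Why: Vanadium-catalysed hydroxyl-directed epoxidation transfers oxygen within an alkoxide–peroxide complex to the allylic alkene C9=C10 on the face of the C8 hydroxyl, which sets C9 and C10 as the β-epoxide and spares the more remote C5=C6 alkene.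

Step 12
Reactants: 18 9β,10β-epoxy-4,4-(ethylenedioxy)-1αH,7αH-15-norguai-5-en-8β-ol
Product: 19 4,4-(ethylenedioxy)-1αH,7αH-15-norguai-5-ene-8β,10β-diol
Conditions: NaAlH2(OCH2CH2OMe)2, THF, 0 °C to rt
Reagents that add atoms: none
Why: In this reductive opening of a 2,3-epoxy alcohol the aluminium hydride bound to the C8 alkoxide delivers hydride to C9, which is also the less substituted epoxide carbon, so the C10–O bond and with it the β-hydroxyl/α-methyl arrangement at C10 are kept.

Step 13
Reactants: 19 4,4-(ethylenedioxy)-1αH,7αH-15-norguai-5-ene-8β,10β-diol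
Product: 20 4,4-(ethylenedioxy)-1αH,5βH,7αH-15-norguaiane-8β,10β-diol
Conditions: H2 (1 atm), [Ir(cod)(PCy3)(py)]PF6 (10 mol %), CH2Cl2, rt
Reagents that add atoms: none
Why: In this hydroxyl-directed hydrogenation the cationic iridium centre binds the β-oriented hydroxyls on C8 and C10, both homoallylic to C5=C6, and adds hydrogen to the β face, which sets C5 with H5 trans to H1.

Step 14
Reactants: 20 4,4-(ethylenedioxy)-1αH,5βH,7αH-15-norguaiane-8β,10β-diol
Product: 21 8β,10β-dihydroxy-1αH,5βH,7αH-15-norguaian-4-one
Conditions: PPTS (cat.), acetone/H2O (10:1), 50 °C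
Reagents that add atoms: water, O
Why: Mild acid-catalysed ketal hydrolysis frees the C4 ketone without dehydrating the tertiary alcohol or enolising toward C5.

Step 15
Reactants: 21 8β,10β-dihydroxy-1αH,5βH,7αH-15-norguaian-4-one
Product: 22 8β,10β-bis(triethylsilyloxy)-1αH,5βH,7αH-15-norguaian-4-one
Conditions: Et3SiOTf (2.5 equiv), 2,6-lutidine, CH2Cl2, −78 to 0 °C
Reagents that add atoms: triethylsilyl trifluoromethanesulfonate, CC[Si](CC)(CC)OS(=O)(=O)C(F)(F)F
Why: Silylation with the silyl triflate and a hindered pyridine base covers both the secondary and the tertiary hydroxyl, so that no alkoxide interferes with the enolate chemistry of steps 16 and 17.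

Step 16
Reactants: 22 8β,10β-bis(triethylsilyloxy)-1αH,5βH,7αH-15-norguaian-4-one
Product: 23 8β,10β-bis(triethylsilyloxy)-1αH,5βH,7αH-15-norguai-3-en-4-yl trifluoromethanesulfonate
Conditions: KN(SiMe3)2, THF, −78 °C; then PhNTf2, −78 to 0 °C
Reagents that add atoms: N-phenylbis(trifluoromethanesulfonimide), O=S(=O)(N(c1ccccc1)S(=O)(=O)C(F)(F)F)C(F)(F)F
Why: Kinetic deprotonation with the hindered amide base takes place at the C3 methylene and not at the C5 ring-fusion methine, and O-sulfonylation of the enolate fixes the C3=C4 double bond as the enol triflate without touching C5.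

Step 17
Reactants: 23 8β,10β-bis(triethylsilyloxy)-1αH,5βH,7αH-15-norguai-3-en-4-yl trifluoromethanesulfonate
Product: 24 8β,10β-bis(triethylsilyloxy)-1αH,5βH,7αH-guai-3-ene
Conditions: MeMgBr, Fe(acac)3 (5 mol %), THF/NMP, −30 °C
Reagents that add atoms: methylmagnesium bromide, C[Mg]Br
Why: Iron-catalysed cross-coupling of the alkenyl triflate with the methyl Grignard reagent (Kumada-type coupling) replaces the triflate by the C15 methyl group with retention of the alkene position.

Step 18
Reactants: 24 8β,10β-bis(triethylsilyloxy)-1αH,5βH,7αH-guai-3-ene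
Product: 25 3α,4α-epoxy-8β,10β-bis(triethylsilyloxy)-1αH,5βH,7αH-guaiane
Conditions: mCPBA, NaHCO3, CH2Cl2, 0 °C
Reagents that add atoms: meta-chloroperoxybenzoic acid, O=C(OO)c1cccc(Cl)c1
Why: Prilezhaev epoxidation of the only alkene should take place on the α face, anti to the pseudo-axial allylic C–H bonds at C5 and C2 of the trans-fused cyclopentene envelope and away from the bulky silyloxy group on the β face of C10, which sets C3 and C4.

Step 19
Reactants: 25 3α,4α-epoxy-8β,10β-bis(triethylsilyloxy)-1αH,5βH,7αH-guaiane
Product: 26 3α,4α-epoxy-1αH,5βH,7αH-guaiane-8β,10β-diol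
Conditions: Bu4NF, THF, rt to 40 °C
Reagents that add atoms: none
Why: Fluoride-mediated desilylation cleaves both triethylsilyl ethers under basic conditions that leave the epoxide untouched.

Step 20
Reactants: 26 3α,4α-epoxy-1αH,5βH,7αH-guaiane-8β,10β-diol; 27 3,4-dimethoxybenzoyl chloride
Product: 28 3α,4α-epoxy-10β-hydroxy-1αH,5βH,7αH-guaian-8β-yl 3,4-dimethoxybenzoate (CNP0304846.1)
Conditions: Et3N, DMAP (cat.), CH2Cl2, 0 °C to rt
Reagents that add atoms: none
Why: DMAP-catalysed acylation (nucleophilic catalysis) takes place at the secondary C8 hydroxyl only, the tertiary C10 hydroxyl being too hindered, and the amine-buffered medium spares the epoxide.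

**Compound list**

1 | cyclopent-2-en-1-one | O=C1C=CCC1 | starting material
2 | 2-iodocyclopent-2-en-1-one | O=C1CCC=C1I | intermediate
3 | 6-iodo-1,4-dioxaspiro[4.4]non-6-ene | IC1=CCCC12OCCO2 | intermediate
4 | (E)-3-methylbut-1-enylboronic acid pinacol ester | CC(C)/C=C/B1OC(C)(C)C(C)(C)O1 | starting material
5 | 6-[(E)-3-methylbut-1-enyl]-1,4-dioxaspiro[4.4]non-6-ene | CC(C)/C=C/C1=CCCC12OCCO2 | intermediate
6 | glycine methyl ester hydrochloride | COC(=O)CN.Cl | starting material
7 | methyl diazoacetate | COC(=O)C=[N+]=[N-] | intermediate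
8 | (tert-butyldimethylsilyloxy)acetaldehyde | CC(C)(C)[Si](C)(C)OCC=O | starting material
9 | methyl 4-(tert-butyldimethylsilyloxy)-2-diazo-3-hydroxybutanoate (racemic at C3) | COC(=O)C(=[N+]=[N-])C(O)CO[Si](C)(C)C(C)(C)C | intermediate
10 | methyl (E)-4-(tert-butyldimethylsilyloxy)-2-diazobut-3-enoate | COC(=O)C(=[N+]=[N-])/C=C/O[Si](C)(C)C(C)(C)C | intermediate
11 | trans-dialkenylcyclopropane: methyl 6-[(E)-2-(tert-butyldimethylsilyloxy)ethenyl]-1-[(E)-3-methylbut-1-enyl]spiro[bicyclo[3.1.0]hexane-2,2'-[1,3]dioxolane]-6-carboxylate, silyloxyvinyl group endo (over the five-membered ring, trans to the alkenyl group on C5) | COC(=O)[C@]1(/C=C/O[Si](C)(C)C(C)(C)C)[C@]2(/C=C/C(C)C)[C@H]1CCC23OCCO3 | intermediate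
12 | cis-dialkenylcyclopropane: C10 epimer of 11, silyloxyvinyl group exo (cis to the alkenyl group on C5 and to H1) | COC(=O)[C@@]1(/C=C/O[Si](C)(C)C(C)(C)C)[C@]2(/C=C/C(C)C)[C@H]1CCC23OCCO3 | intermediate
13 | methyl 8β-(tert-butyldimethylsilyloxy)-4,4-(ethylenedioxy)-1αH,7αH-15-norguaia-5,9-dien-14-oate (7β-isopropyl; H1, H7, H8 cis) | CC(C)(C)[Si](C)(C)O[C@@H]2C=C(C(=O)OC)[C@@H]3CCC4(OCCO4)C3=C[C@@H]2C(C)C | intermediate
14 | 8β-(tert-butyldimethylsilyloxy)-4,4-(ethylenedioxy)-1αH,7αH-15-norguaia-5,9-dien-14-ol | CC(C)(C)[Si](C)(C)O[C@@H]2C=C(CO)[C@@H]3CCC4(OCCO4)C3=C[C@@H]2C(C)C | intermediate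
15 | 14-methanesulfonate of 14 (allylic mesylate) | CC(C)(C)[Si](C)(C)O[C@@H]2C=C(COS(C)(=O)=O)[C@@H]3CCC4(OCCO4)C3=C[C@@H]2C(C)C | intermediate
16 | 8β-(tert-butyldimethylsilyloxy)-4,4-(ethylenedioxy)-1αH,7αH-15-norguaia-5,9-diene | CC(C)(C)[Si](C)(C)O[C@@H]2C=C(C)[C@@H]3CCC4(OCCO4)C3=C[C@@H]2C(C)C | intermediate
17 | 4,4-(ethylenedioxy)-1αH,7αH-15-norguaia-5,9-dien-8β-ol | O[C@@H]2C=C(C)[C@@H]3CCC4(OCCO4)C3=C[C@@H]2C(C)C | intermediate
18 | 9β,10β-epoxy-4,4-(ethylenedioxy)-1αH,7αH-15-norguai-5-en-8β-ol (10α-methyl) | O[C@@H]2[C@@H]5O[C@]5(C)[C@@H]3CCC4(OCCO4)C3=C[C@@H]2C(C)C | intermediate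
19 | 4,4-(ethylenedioxy)-1αH,7αH-15-norguai-5-ene-8β,10β-diol (10α-methyl) | O[C@@H]2C[C@](C)(O)[C@@H]3CCC4(OCCO4)C3=C[C@@H]2C(C)C | intermediate
20 | 4,4-(ethylenedioxy)-1αH,5βH,7αH-15-norguaiane-8β,10β-diol | O[C@@H]2C[C@](C)(O)[C@@H]3CCC4(OCCO4)[C@H]3C[C@@H]2C(C)C | intermediate
21 | 8β,10β-dihydroxy-1αH,5βH,7αH-15-norguaian-4-one | O[C@@H]2C[C@](C)(O)[C@@H]3CCC(=O)[C@H]3C[C@@H]2C(C)C | intermediate
22 | 8β,10β-bis(triethylsilyloxy)-1αH,5βH,7αH-15-norguaian-4-one | CC[Si](CC)(CC)O[C@@H]2C[C@](C)(O[Si](CC)(CC)CC)[C@@H]3CCC(=O)[C@H]3C[C@@H]2C(C)C | intermediate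
23 | 8β,10β-bis(triethylsilyloxy)-1αH,5βH,7αH-15-norguai-3-en-4-yl trifluoromethanesulfonate | CC[Si](CC)(CC)O[C@@H]2C[C@](C)(O[Si](CC)(CC)CC)[C@@H]3CC=C(OS(=O)(=O)C(F)(F)F)[C@H]3C[C@@H]2C(C)C | intermediate
24 | 8β,10β-bis(triethylsilyloxy)-1αH,5βH,7αH-guai-3-ene | CC[Si](CC)(CC)O[C@@H]2C[C@](C)(O[Si](CC)(CC)CC)[C@@H]3CC=C(C)[C@H]3C[C@@H]2C(C)C | intermediate
25 | 3α,4α-epoxy-8β,10β-bis(triethylsilyloxy)-1αH,5βH,7αH-guaiane | CC[Si](CC)(CC)O[C@@H]2C[C@](C)(O[Si](CC)(CC)CC)[C@@H]3C[C@H]4O[C@@]4(C)[C@H]3C[C@@H]2C(C)C | intermediate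
26 | 3α,4α-epoxy-1αH,5βH,7αH-guaiane-8β,10β-diol | O[C@@H]2C[C@](C)(O)[C@@H]3C[C@H]4O[C@@]4(C)[C@H]3C[C@@H]2C(C)C | intermediate
27 | 3,4-dimethoxybenzoyl chloride | COc1ccc(C(Cl)=O)cc1OC | starting material
28 | 3α,4α-epoxy-10β-hydroxy-1αH,5βH,7αH-guaian-8β-yl 3,4-dimethoxybenzoate (CNP0304846.1) | COc1ccc(C(=O)O[C@@H]2C[C@](C)(O)[C@@H]3C[C@H]4O[C@@]4(C)[C@H]3C[C@@H]2C(C)C)cc1OC | target

**Step count and risks**

Total: 20 steps. Longest linear sequence: 17 steps (steps 1–3 and 7–20, from cyclopent-2-en-1-one); steps 4–6 form the three-step side branch.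

Steps most likely to fail:

Step 7. The carbenoid may discriminate poorly between the two faces of the cyclic, trisubstituted alkene, a poorer match for the prolinate catalyst than the mono- and cis-disubstituted alkenes on which its selectivity rests, so that the ring system is formed with low enantiomeric purity. The fallback secures enantiomeric purity by resolution instead of by the catalyst. It leaves the route at silyl ether 16: after desilylation as in step 10 the crude alcohol is esterified with (S)-O-methylmandelic acid (DCC, DMAP, CH2Cl2; Steglich esterification). The two diastereomeric esters, (S)-O-methylmandelate of 17 F1 and (S)-O-methylmandelate of the enantiomer of 17 F2, are separated by chromatography or crystallisation. F1 is cleaved with K2CO3 in MeOH, and the route is rejoined at 17 as a single enantiomer.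

Step 13. Hydrogen delivery to the hindered C5=C6 alkene may be slow or unselective, for example because the 1,3-diol binds the iridium centre as a chelate and deactivates it. The fallback sets C5 under thermodynamic instead of kinetic control. It sets out from 19: ketal hydrolysis (PPTS, acetone/H2O) gives 8β,10β-dihydroxy-1αH,7αH-15-norguai-5-en-4-one F3. Hydrogenation of the enone double bond (H2, Pd/C, EtOAc) gives the saturated ketone as a mixture at C5 that contains the cis-fused ketone F4. NaOMe in MeOH then equilibrates C5 through the C4 enolate toward the trans-fused ketone, which is expected to be the more stable epimer because both ring-fusion bonds are pseudo-equatorial. The route is rejoined at 21.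

Step 18. The peracid may attack mainly the β face if shielding of the α face by the allylic C5–C6 bond outweighs the torsional preference and the effect of the C10 silyloxy group. The fallback inverts the facial outcome by a two-stage anti addition. It sets out from 24: NBS in aqueous THF (NaHCO3, 0 °C) forms the bromonium ion on the same β face, and water opens it at the tertiary C4 from the α face to give the 3β-bromo-4α-hydroxy compound, bromohydrin F5. K2CO3 in MeOH then closes the α-epoxide by intramolecular SN2 displacement at C3, and the route is rejoined at 25.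

Further compounds
F1 | step 7 | (S)-O-methylmandelate of 17 | CO[C@H](C(=O)O[C@@H]2C=C(C)[C@@H]3CCC4(OCCO4)C3=C[C@@H]2C(C)C)c1ccccc1
F2 | step 7 | (S)-O-methylmandelate of the enantiomer of 17 | CO[C@H](C(=O)O[C@H]2C=C(C)[C@H]3CCC4(OCCO4)C3=C[C@H]2C(C)C)c1ccccc1
F3 | step 13 | 8β,10β-dihydroxy-1αH,7αH-15-norguai-5-en-4-one | O[C@@H]2C[C@](C)(O)[C@@H]3CCC(=O)C3=C[C@@H]2C(C)C
F4 | step 13 | 8β,10β-dihydroxy-1αH,5αH,7αH-15-norguaian-4-one (cis-fused C5 epimer of 21) | O[C@@H]2C[C@](C)(O)[C@@H]3CCC(=O)[C@@H]3C[C@@H]2C(C)C
F5 | step 18 | 3β-bromo-8β,10β-bis(triethylsilyloxy)-1αH,5βH,7αH-guaian-4α-ol (bromohydrin) | CC[Si](CC)(CC)O[C@@H]2C[C@](C)(O[Si](CC)(CC)CC)[C@@H]3C[C@H](Br)[C@@](C)(O)[C@H]3C[C@@H]2C(C)C
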